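**Retrosynthetic overview**

1. Molephantinin ⇐ E1cB opening of a 4,5‑epoxide by the C2 ketone (sets C3=C4 Z, keeps C5–O) ⇐ outer‑face epoxidation of the (1(10)E,4E)‑germacradienolide 25 ⇐ C2 oxidation, C8 tigloylation and C11 methylenation of bicyclic lactone 17.
2. Key disconnection: C5–C6 (ring‑closing), together with C4–C15 and O6–C12: a nickel‑catalysed methylative alkyne–aldehyde macrocyclisation/lactonisation of the acyclic ynal 15.
3. Ring order: the ten‑membered carbocycle closes first (C5–C6) and the γ‑lactone second (O6–C12), both in step 12; no other permanent ring is made.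
4. Enabling feature: C6 (carbinol, ring fusion) is flanked by C5 and by C4, which carries the C15 methyl; read back through the epoxide, the ring contains the allylic alcohol C6(O)–C5H=C4(CH3), the sum of an aldehyde (C6), a terminal alkyne (C4≡C5) and a methyl group, and O6 lies γ to C12 on the C7 side chain, so the same alkoxide closes the five‑membered lactone.
5. 15 ⇐ Evans syn‑aldol (C7, C8) of succinate imide 11 with aldehyde 8; 8 ⇐ carboalumination (E‑C1=C10) and propargylation (C2–C3) starting from silyl butynyl ether 1.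

Key step: step 12

Remark: atoms are cited by germacrane numbering (C1–C15; lactone oxygen on C6, ester oxygen on C8).
Remark (assumption): the C2 carbinol configuration set in step 3 is immaterial because C2 becomes the ketone in step 17; it is drawn S throughout, and the enantiomeric catalyst would serve equally.

**Route**

Step 1
Reactants: 1 tert-butyl(but-3-yn-1-yloxy)dimethylsilane
Product: 2 (E)-5-[(tert-butyldimethylsilyl)oxy]-3-methylpent-2-en-1-ol
Conditions: AlMe3 (2.5 equiv), Cp2ZrCl2 (0.2 equiv), CH2Cl2, 0 °C to rt; then n-BuLi, THF, −78 to 0 °C; (CH2O)n, rt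
Reagents that add atoms: trimethylaluminium C[Al](C)C; formaldehyde (as paraformaldehyde) C=O
Why: Negishi carboalumination adds CH3 and aluminium syn across the terminal alkyne with aluminium on the terminal carbon, and hydroxymethylation of the derived alanate with retention should give the E‑trisubstituted C1=C10 olefin with C2 attached.

Step 2
Reactants: 2 (E)-5-[(tert-butyldimethylsilyl)oxy]-3-methylpent-2-en-1-ol
Product: 3 (E)-5-[(tert-butyldimethylsilyl)oxy]-3-methylpent-2-enal
Conditions: MnO2, CH2Cl2, rt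
Reagents that add atoms: none
Why: Allylic oxidation with MnO2 is selective for the allylic alcohol and should leave the olefin geometry and the silyl ether intact.

Step 3
Reactants: 3 (E)-5-[(tert-butyldimethylsilyl)oxy]-3-methylpent-2-enal + 4 allenylboronic acid pinacol ester
Product: 5 (4S,5E)-8-[(tert-butyldimethylsilyl)oxy]-6-methyloct-5-en-1-yn-4-ol
Conditions: 4 (1.5 equiv), (S)-TRIP phosphoric acid (10 mol %), 4 Å MS, toluene, −20 °C
Reagents that add atoms: none
Why: Brønsted‑acid‑catalysed carbonyl propargylation, in which the allenylboronate adds 1,2 to the enal through a closed six‑membered SE2' transition state organised by the chiral phosphoric acid, which sets the C2 carbinol (a centre that is destroyed later).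

Step 4
Reactants: 5 (4S,5E)-8-[(tert-butyldimethylsilyl)oxy]-6-methyloct-5-en-1-yn-4-ol
Product: 6 tert-butyl{[(3E,5S)-5-[(4-methoxybenzyl)oxy]-3-methyloct-3-en-7-yn-1-yl]oxy}dimethylsilane
Conditions: NaH, 4-methoxybenzyl chloride, Bu4NI (cat.), THF/DMF, 0 °C to rt
Reagents that add atoms: 4-methoxybenzyl chloride COc1ccc(CCl)cc1
Why: Williamson etherification of the sodium alkoxide installs a C2 protecting group that should survive fluoride, aluminium and zinc reagents and amide base and is removable oxidatively.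

Step 5
Reactants: 6 tert-butyl{[(3E,5S)-5-[(4-methoxybenzyl)oxy]-3-methyloct-3-en-7-yn-1-yl]oxy}dimethylsilane
Product: 7 (3E,5S)-5-[(4-methoxybenzyl)oxy]-3-methyloct-3-en-7-yn-1-ol
Conditions: Bu4NF, THF, 0 °C
Reagents that add atoms: none
Why: Fluoride‑induced desilylation frees the primary alcohol while the benzylic ether and the alkyne are inert.

Step 6
Reactants: 7 (3E,5S)-5-[(4-methoxybenzyl)oxy]-3-methyloct-3-en-7-yn-1-ol
Product: 8 (3E,5S)-5-[(4-methoxybenzyl)oxy]-3-methyloct-3-en-7-ynal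
Conditions: Dess–Martin periodinane, pyridine, CH2Cl2, 0 °C; used crude at once
Reagents that add atoms: none
Why: Dess–Martin oxidation under buffered, non‑enolising conditions should give the β,γ‑unsaturated aldehyde without migration of the C1=C10 double bond into conjugation.

Step 7
Reactants: 9 (R)-4-benzyloxazolidin-2-one + 10 methyl 4-chloro-4-oxobutanoate
Product: 11 methyl 4-[(R)-4-benzyl-2-oxooxazolidin-3-yl]-4-oxobutanoate
Conditions: n-BuLi, THF, −78 °C; then 10
Reagents that add atoms: none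
Why: N‑Acylation of the lithiated oxazolidinone by the acid chloride is much faster than attack on the methyl ester.

Step 8
Reactants: 11 methyl 4-[(R)-4-benzyl-2-oxooxazolidin-3-yl]-4-oxobutanoate + 8 (3E,5S)-5-[(4-methoxybenzyl)oxy]-3-methyloct-3-en-7-ynal
Product: 12 methyl (3R,4S,6E,8S)-3-{[(R)-4-benzyl-2-oxooxazolidin-3-yl]carbonyl}-4-hydroxy-8-[(4-methoxybenzyl)oxy]-6-methylundec-6-en-10-ynoate
Conditions: 11, Bu2BOTf, i-Pr2NEt, CH2Cl2, −78 to 0 °C; 8, −78 to 0 °C; pH 7 buffer, MeOH, H2O2
Reagents that add atoms: none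
Why: Evans syn‑aldol reaction, in which the Z‑boron enolate of the imide (enolised in preference to the ester) reacts through a Zimmerman–Traxler chair whose one face is shielded by the (R)-benzyl auxiliary, setting C7 and C8 in the syn relationship and absolute sense of the target.

Step 9
Reactants: 12 methyl (3R,4S,6E,8S)-3-{[(R)-4-benzyl-2-oxooxazolidin-3-yl]carbonyl}-4-hydroxy-8-[(4-methoxybenzyl)oxy]-6-methylundec-6-en-10-ynoate
Product: 13 methyl (3R,4S,6E,8S)-4-hydroxy-3-[methoxy(methyl)carbamoyl]-8-[(4-methoxybenzyl)oxy]-6-methylundec-6-en-10-ynoate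
Conditions: MeNHOMe·HCl, AlMe3, CH2Cl2, −10 to 0 °C
Reagents that add atoms: N,O-dimethylhydroxylamine hydrochloride CNOC.Cl
Why: Weinreb transamination, in which the aluminium amide, directed by the C8 aluminium alkoxide, attacks the exocyclic imide carbonyl and releases the auxiliary without touching the methyl ester.

Step 10
Reactants: 13 methyl (3R,4S,6E,8S)-4-hydroxy-3-[methoxy(methyl)carbamoyl]-8-[(4-methoxybenzyl)oxy]-6-methylundec-6-en-10-ynoate
Product: 14 methyl (3R,4S,6E,8S)-4-[(tert-butyldimethylsilyl)oxy]-3-[methoxy(methyl)carbamoyl]-8-[(4-methoxybenzyl)oxy]-6-methylundec-6-en-10-ynoate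
Conditions: TBSOTf, 2,6-lutidine, CH2Cl2, −78 °C
Reagents that add atoms: tert-butyldimethylsilyl triflate CC(C)(C)[Si](C)(C)OS(=O)(=O)C(F)(F)F
Why: Silylation with the triflate protects the hindered C8 hydroxyl so that it can neither lactonise onto C12 nor compete with O6 later.

Step 11
Reactants: 14 methyl (3R,4S,6E,8S)-4-[(tert-butyldimethylsilyl)oxy]-3-[methoxy(methyl)carbamoyl]-8-[(4-methoxybenzyl)oxy]-6-methylundec-6-en-10-ynoate
Product: 15 methyl (3R,4S,6E,8S)-4-[(tert-butyldimethylsilyl)oxy]-3-formyl-8-[(4-methoxybenzyl)oxy]-6-methylundec-6-en-10-ynoate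
Conditions: i-Bu2AlH (1.1 equiv), THF, −78 °C; aq. KNa tartrate
Reagents that add atoms: none
Why: Weinreb amide reduction, in which i-Bu2AlH forms a chelated tetrahedral intermediate that collapses to the C6 aldehyde only on work‑up and, with one equivalent at −78 °C, the amide should react ahead of the methyl ester.

Step 12
Reactants: 15 methyl (3R,4S,6E,8S)-4-[(tert-butyldimethylsilyl)oxy]-3-formyl-8-[(4-methoxybenzyl)oxy]-6-methylundec-6-en-10-ynoate
Product: 17 (3aS,4S,6E,8S,10E,11aR)-4-[(tert-butyldimethylsilyl)oxy]-8-[(4-methoxybenzyl)oxy]-6,10-dimethyl-3a,4,5,8,9,11a-hexahydrocyclodeca[b]furan-2(3H)-one, via macrocyclic hydroxy ester zinc alkoxide 16 (not isolated)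
Conditions: Ni(cod)2 (20 mol %), IMes (20 mol %), Me2Zn (3 equiv), THF (0.003 M, slow addition of 15), 0 °C to rt; then 40 °C; aq. NH4Cl
Reagents that add atoms: dimethylzinc C[Zn]C
Why: Proposed new method: zerovalent nickel should bind the terminal alkyne and the aldehyde of 15 and couple them oxidatively to an oxanickelacyclopentene (C5–C6 bond, nickel on C4), after which Me2Zn transfers methyl to nickel and C(sp2)–CH3 reductive elimination releases the methylzinc alkoxide 16 and zerovalent nickel; since aldehyde carbon and methyl add to the same side of the alkyne, C6 and C15 end cis and the ring olefin C4=C5 is E. The closest known reaction types are the nickel‑catalysed three‑component alkylative coupling of alkynes, aldehydes and organozincs (known between separate partners and in five‑ and six‑membered ynal cyclisations) and the nickel‑catalysed reductive macrocyclisation of terminal ynals to endocyclic E‑allylic alcohols (known for twelve‑membered and larger rings); their union in a ten‑membered closure is new. The ten‑membered ring closes in the endo mode (aldehyde carbon to the terminal alkyne carbon C5, favoured by the unhindered terminus and the small carbene ligand), and the γ‑lactone then closes by 5-exo-trig attack of the C6 zinc alkoxide on the C12 methyl ester. The one new stereocentre, C6, is controlled by C7 (Felkin–Anh addition anti to the C8 branch, which places O6 syn to C11 and gives the 6,7-trans lactone). The step needs ring closure to outrun direct methyl addition to the aldehyde and oligomerisation, which slow addition at high dilution, the absence of β‑hydrogens on methyl (no reductive pathway) and the low uncatalysed reactivity of Me2Zn toward aldehydes should secure.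

Step 13
Reactants: 17 (3aS,4S,6E,8S,10E,11aR)-4-[(tert-butyldimethylsilyl)oxy]-8-[(4-methoxybenzyl)oxy]-6,10-dimethyl-3a,4,5,8,9,11a-hexahydrocyclodeca[b]furan-2(3H)-one
Product: 20 (3aS,4S,6E,8S,10E,11aR)-4-[(tert-butyldimethylsilyl)oxy]-8-[(4-methoxybenzyl)oxy]-6,10-dimethyl-3-methylene-3a,4,5,8,9,11a-hexahydrocyclodeca[b]furan-2(3H)-one, via Mannich base 18 (not isolated), via trimethylammonium iodide 19 (not isolated)
Conditions: LiN(i-Pr)2, THF, −78 °C; CH2=NMe2+ I−, −78 °C to rt; MeI, MeOH, rt; NaHCO3 (aq), CH2Cl2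
Reagents that add atoms: Eschenmoser's salt C=[N+](C)C.[I-]
Why: Enolate Mannich reaction with Eschenmoser's salt at C11 (the only acidic position), N‑methylation and Hofmann‑type elimination should install the exocyclic C11=C13 methylene without touching the C7 stereocentre.

Step 14
Reactants: 20 (3aS,4S,6E,8S,10E,11aR)-4-[(tert-butyldimethylsilyl)oxy]-8-[(4-methoxybenzyl)oxy]-6,10-dimethyl-3-methylene-3a,4,5,8,9,11a-hexahydrocyclodeca[b]furan-2(3H)-one
Product: 21 (3aR,4S,6E,8S,10E,11aR)-4-hydroxy-8-[(4-methoxybenzyl)oxy]-6,10-dimethyl-3-methylene-3a,4,5,8,9,11a-hexahydrocyclodeca[b]furan-2(3H)-one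
Conditions: HF·pyridine, pyridine, THF, 0 °C to rt
Reagents that add atoms: none
Why: Buffered HF·pyridine desilylation removes the secondary silyl ether while the benzylic ether, the lactone and the acid‑sensitive 1,5-diene should survive.

Step 15
Reactants: 21 (3aR,4S,6E,8S,10E,11aR)-4-hydroxy-8-[(4-methoxybenzyl)oxy]-6,10-dimethyl-3-methylene-3a,4,5,8,9,11a-hexahydrocyclodeca[b]furan-2(3H)-one + 22 (E)-2-methylbut-2-enoyl chloride
Product: 23 (3aR,4S,6E,8S,10E,11aR)-8-[(4-methoxybenzyl)oxy]-6,10-dimethyl-3-methylene-2-oxo-2,3,3a,4,5,8,9,11a-octahydrocyclodeca[b]furan-4-yl (E)-2-methylbut-2-enoate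
Conditions: 22, DMAP, Et3N, CH2Cl2, 0 °C to rt
Reagents that add atoms: none
Why: DMAP‑catalysed acylation of the only free hydroxyl (C8) by the acid chloride, under which the E (tiglate) geometry is not at risk.

Step 16
Reactants: 23 (3aR,4S,6E,8S,10E,11aR)-8-[(4-methoxybenzyl)oxy]-6,10-dimethyl-3-methylene-2-oxo-2,3,3a,4,5,8,9,11a-octahydrocyclodeca[b]furan-4-yl (E)-2-methylbut-2-enoate
Product: 24 (3aR,4S,6E,8S,10E,11aR)-8-hydroxy-6,10-dimethyl-3-methylene-2-oxo-2,3,3a,4,5,8,9,11a-octahydrocyclodeca[b]furan-4-yl (E)-2-methylbut-2-enoate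
Conditions: DDQ, CH2Cl2/pH 7 buffer, 0 °C
Reagents that add atoms: none
Why: Oxidative cleavage of the 4-methoxybenzyl ether by DDQ (hydride abstraction, hemiacetal hydrolysis) liberates the allylic C2 alcohol and leaves esters and olefins untouched.

Step 17
Reactants: 24 (3aR,4S,6E,8S,10E,11aR)-8-hydroxy-6,10-dimethyl-3-methylene-2-oxo-2,3,3a,4,5,8,9,11a-octahydrocyclodeca[b]furan-4-yl (E)-2-methylbut-2-enoate
Product: 25 (3aR,4S,6E,10E,11aR)-6,10-dimethyl-3-methylene-2,8-dioxo-2,3,3a,4,5,8,9,11a-octahydrocyclodeca[b]furan-4-yl (E)-2-methylbut-2-enoate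
Conditions: Dess–Martin periodinane, pyridine, CH2Cl2, 0 °C
Reagents that add atoms: none
Why: Dess–Martin oxidation of the allylic alcohol gives the C1=C10 enone, which deactivates that olefin toward peracid and acidifies C3–H for the last step.

Step 18
Reactants: 25 (3aR,4S,6E,10E,11aR)-6,10-dimethyl-3-methylene-2,8-dioxo-2,3,3a,4,5,8,9,11a-octahydrocyclodeca[b]furan-4-yl (E)-2-methylbut-2-enoate
Product: 27 molephantinin, via epoxy ketone 26 (not isolated)
Conditions: mCPBA, CH2Cl2, −20 °C; then Et3N, 0 °C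
Reagents that add atoms: 3-chloroperbenzoic acid OOC(=O)c1cccc(Cl)c1
Why: Prilezhaev epoxidation should occur only at the electron‑rich C4=C5 olefin and from its outer face in the crown conformation (C6–H eclipsing the olefin to avoid allylic 1,3-strain with C15, oxygen delivered syn to O6), which sets C5, and triethylamine then opens the β,γ‑epoxy ketone by E1cB elimination from C3 with retention at C5, the Z geometry of C3=C4 being imposed because a planar E,E cross‑conjugated dienone cannot be spanned by the ten‑membered ring.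

**Compound list**

1 | tert-butyl(but-3-yn-1-yloxy)dimethylsilane | C#CCCO[Si](C)(C)C(C)(C)C | starting material
2 | (E)-5-[(tert-butyldimethylsilyl)oxy]-3-methylpent-2-en-1-ol | OC/C=C(\C)CCO[Si](C)(C)C(C)(C)C | intermediate
3 | (E)-5-[(tert-butyldimethylsilyl)oxy]-3-methylpent-2-enal | O=C/C=C(\C)CCO[Si](C)(C)C(C)(C)C | intermediate
4 | allenylboronic acid pinacol ester | C=C=CB1OC(C)(C)C(C)(C)O1 | starting material
5 | (4S,5E)-8-[(tert-butyldimethylsilyl)oxy]-6-methyloct-5-en-1-yn-4-ol | C#CC[C@H](O)/C=C(\C)CCO[Si](C)(C)C(C)(C)C | intermediate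
6 | tert-butyl{[(3E,5S)-5-[(4-methoxybenzyl)oxy]-3-methyloct-3-en-7-yn-1-yl]oxy}dimethylsilane | C#CC[C@H](OCc1ccc(OC)cc1)/C=C(\C)CCO[Si](C)(C)C(C)(C)C | intermediate
7 | (3E,5S)-5-[(4-methoxybenzyl)oxy]-3-methyloct-3-en-7-yn-1-ol | C#CC[C@H](OCc1ccc(OC)cc1)/C=C(\C)CCO | intermediate
8 | (3E,5S)-5-[(4-methoxybenzyl)oxy]-3-methyloct-3-en-7-ynal | C#CC[C@H](OCc1ccc(OC)cc1)/C=C(\C)CC=O | intermediate
9 | (R)-4-benzyloxazolidin-2-one | O=C1N[C@H](Cc2ccccc2)CO1 | starting material
10 | methyl 4-chloro-4-oxobutanoate | COC(=O)CCC(=O)Cl | starting material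
11 | methyl 4-[(R)-4-benzyl-2-oxooxazolidin-3-yl]-4-oxobutanoate | COC(=O)CCC(=O)N1[C@H](Cc2ccccc2)COC1=O | intermediate
12 | methyl (3R,4S,6E,8S)-3-{[(R)-4-benzyl-2-oxooxazolidin-3-yl]carbonyl}-4-hydroxy-8-[(4-methoxybenzyl)oxy]-6-methylundec-6-en-10-ynoate | COC(=O)C[C@@H](C(=O)N1[C@H](Cc2ccccc2)COC1=O)[C@@H](O)C/C(C)=C/[C@@H](OCc1ccc(OC)cc1)CC#C | intermediate
13 | methyl (3R,4S,6E,8S)-4-hydroxy-3-[methoxy(methyl)carbamoyl]-8-[(4-methoxybenzyl)oxy]-6-methylundec-6-en-10-ynoate | COC(=O)C[C@@H](C(=O)N(C)OC)[C@@H](O)C/C(C)=C/[C@@H](OCc1ccc(OC)cc1)CC#C | intermediate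
14 | methyl (3R,4S,6E,8S)-4-[(tert-butyldimethylsilyl)oxy]-3-[methoxy(methyl)carbamoyl]-8-[(4-methoxybenzyl)oxy]-6-methylundec-6-en-10-ynoate | COC(=O)C[C@@H](C(=O)N(C)OC)[C@@H](O[Si](C)(C)C(C)(C)C)C/C(C)=C/[C@@H](OCc1ccc(OC)cc1)CC#C | intermediate
15 | methyl (3R,4S,6E,8S)-4-[(tert-butyldimethylsilyl)oxy]-3-formyl-8-[(4-methoxybenzyl)oxy]-6-methylundec-6-en-10-ynoate | COC(=O)C[C@@H](C=O)[C@@H](O[Si](C)(C)C(C)(C)C)C/C(C)=C/[C@@H](OCc1ccc(OC)cc1)CC#C | intermediate
16 | methyl 2-[(1S,2R,3E,6S,7E,10S)-10-[(tert-butyldimethylsilyl)oxy]-2-hydroxy-6-[(4-methoxybenzyl)oxy]-4,8-dimethylcyclodeca-3,7-dien-1-yl]acetate (formed as its methylzinc alkoxide) | COC(=O)C[C@H]1[C@H](O)/C=C(\C)C[C@H](OCc2ccc(OC)cc2)/C=C(\C)C[C@@H]1O[Si](C)(C)C(C)(C)C | intermediate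
17 | (3aS,4S,6E,8S,10E,11aR)-4-[(tert-butyldimethylsilyl)oxy]-8-[(4-methoxybenzyl)oxy]-6,10-dimethyl-3a,4,5,8,9,11a-hexahydrocyclodeca[b]furan-2(3H)-one (6,7-trans lactone) | O=C1C[C@H]2[C@H](O1)/C=C(\C)C[C@H](OCc3ccc(OC)cc3)/C=C(\C)C[C@@H]2O[Si](C)(C)C(C)(C)C | intermediate
18 | 3-[(dimethylamino)methyl] derivative of 17 (C11 epimers) | O=C1C(CN(C)C)[C@H]2[C@H](O1)/C=C(\C)C[C@H](OCc3ccc(OC)cc3)/C=C(\C)C[C@@H]2O[Si](C)(C)C(C)(C)C | intermediate
19 | trimethylammonium iodide of 18 | O=C1C(C[N+](C)(C)C)[C@H]2[C@H](O1)/C=C(\C)C[C@H](OCc3ccc(OC)cc3)/C=C(\C)C[C@@H]2O[Si](C)(C)C(C)(C)C.[I-] | intermediate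
20 | (3aS,4S,6E,8S,10E,11aR)-4-[(tert-butyldimethylsilyl)oxy]-8-[(4-methoxybenzyl)oxy]-6,10-dimethyl-3-methylene-3a,4,5,8,9,11a-hexahydrocyclodeca[b]furan-2(3H)-one | O=C1C(=C)[C@H]2[C@H](O1)/C=C(\C)C[C@H](OCc3ccc(OC)cc3)/C=C(\C)C[C@@H]2O[Si](C)(C)C(C)(C)C | intermediate
21 | (3aR,4S,6E,8S,10E,11aR)-4-hydroxy-8-[(4-methoxybenzyl)oxy]-6,10-dimethyl-3-methylene-3a,4,5,8,9,11a-hexahydrocyclodeca[b]furan-2(3H)-one | O=C1C(=C)[C@H]2[C@H](O1)/C=C(\C)C[C@H](OCc3ccc(OC)cc3)/C=C(\C)C[C@@H]2O | intermediate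
22 | (E)-2-methylbut-2-enoyl chloride (tigloyl chloride) | C/C=C(\C)C(Cl)=O | starting material
23 | (3aR,4S,6E,8S,10E,11aR)-8-[(4-methoxybenzyl)oxy]-6,10-dimethyl-3-methylene-2-oxo-2,3,3a,4,5,8,9,11a-octahydrocyclodeca[b]furan-4-yl (E)-2-methylbut-2-enoate | O=C1C(=C)[C@H]2[C@H](O1)/C=C(\C)C[C@H](OCc3ccc(OC)cc3)/C=C(\C)C[C@@H]2OC(=O)/C(C)=C/C | intermediate
24 | (3aR,4S,6E,8S,10E,11aR)-8-hydroxy-6,10-dimethyl-3-methylene-2-oxo-2,3,3a,4,5,8,9,11a-octahydrocyclodeca[b]furan-4-yl (E)-2-methylbut-2-enoate | O=C1C(=C)[C@H]2[C@H](O1)/C=C(\C)C[C@H](O)/C=C(\C)C[C@@H]2OC(=O)/C(C)=C/C | intermediate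
25 | (3aR,4S,6E,10E,11aR)-6,10-dimethyl-3-methylene-2,8-dioxo-2,3,3a,4,5,8,9,11a-octahydrocyclodeca[b]furan-4-yl (E)-2-methylbut-2-enoate | O=C1C(=C)[C@H]2[C@H](O1)/C=C(\C)CC(=O)/C=C(\C)C[C@@H]2OC(=O)/C(C)=C/C | intermediate
26 | (1(10)E)-(4R,5R,6S,7R,8S)-4,5-epoxy-2-oxo-8-[(E)-2-methylbut-2-enoyloxy]germacra-1(10),11(13)-dien-12,6-olide | O=C1C(=C)[C@H]2[C@H](O1)[C@H]3O[C@]3(C)CC(=O)/C=C(\C)C[C@@H]2OC(=O)/C(C)=C/C | intermediate
27 | molephantinin, (1(10)E,3Z)-(5S,6S,7R,8S)-5-hydroxy-2-oxo-8-[(E)-2-methylbut-2-enoyloxy]germacra-1(10),3,11(13)-trien-12,6-olide | C=C1C(=O)O[C@H]2[C@H]1[C@@H](OC(=O)/C(C)=C/C)C/C(C)=C/C(=O)/C=C(/C)[C@@H]2O | target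

**Step count and risks**

Total step count: 18. Longest linear sequence: 17 (steps 1–6 and 8–18; step 7 is the side branch).

Steps most likely to fail:

Step 12 (proposed new method). The ten‑membered nickelacycle may form too slowly, so that direct methyl transfer from zinc to the aldehyde, alkyne oligomerisation or closure in the exo mode (bond to C4) take over; the aldehyde face selection may also be poor. The fallback forms the same bond by known chemistry and sets out from 14. Zirconium‑catalysed carboalumination of the terminal alkyne (AlMe3, Cp2ZrCl2, CH2Cl2, 0 °C; then I2), with amide and ester expected to survive as aluminium complexes, gives the (E)-iodoalkene Weinreb amide F1. Reduction with i-Bu2AlH at −78 °C gives the iodo aldehyde F2. Nozaki–Hiyama–Kishi macrocyclisation (CrCl2, NiCl2 cat., DMSO/THF, high dilution), with the olefin geometry carried by the iodide, closes C5–C6 and comes back to the route at hydroxy ester 16, which catalytic DBU lactonises to 17.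

Step 18. m-Chlorobenzoic acid may open the epoxy germacradienone transannularly onto C1=C10 before the base acts, and face selectivity at C4=C5 may erode. The fallback avoids both peracid and epoxide and sets out from 25. Photooxygenation (O2, tetraphenylporphyrin, hν, CH2Cl2, −20 °C) should effect a Schenck ene reaction on the outer face of C4=C5 with abstraction of the ketone‑activated C3–H, giving the C5 hydroperoxide F3 with the C3=C4 olefin already in place (any 4(15)-isomer would be conjugated by Et3N). Reduction with PPh3 comes back to the route at 27.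

Step 13. The amide base may act on the strained trans‑fused lactone in other ways than C11 deprotonation (ring opening), and the liberated amines may add back to the new Michael acceptor so that the elimination stalls. The fallback uses no strong base and sets out from 17. Condensation with tert-butoxybis(dimethylamino)methane (Bredereck's reagent, neat, 60 °C) gives the enamino lactone F4. Reduction with i-Bu2AlH at −78 °C followed by silica gel work‑up (hydride addition then loss of dimethylamine) comes back to the route at 20.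

Further compounds
F1 | step 12 | methyl (3R,4S,6E,8S,10E)-4-[(tert-butyldimethylsilyl)oxy]-11-iodo-3-[methoxy(methyl)carbamoyl]-8-[(4-methoxybenzyl)oxy]-6,10-dimethylundeca-6,10-dienoate | COC(=O)C[C@@H](C(=O)N(C)OC)[C@@H](O[Si](C)(C)C(C)(C)C)C/C(C)=C/[C@@H](OCc1ccc(OC)cc1)C/C(C)=C/I
F2 | step 12 | methyl (3R,4S,6E,8S,10E)-4-[(tert-butyldimethylsilyl)oxy]-3-formyl-11-iodo-8-[(4-methoxybenzyl)oxy]-6,10-dimethylundeca-6,10-dienoate | COC(=O)C[C@@H](C=O)[C@@H](O[Si](C)(C)C(C)(C)C)C/C(C)=C/[C@@H](OCc1ccc(OC)cc1)C/C(C)=C/I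
F3 | step 18 | (1(10)E,3Z)-(5S,6S,7R,8S)-5-hydroperoxy-2-oxo-8-[(E)-2-methylbut-2-enoyloxy]germacra-1(10),3,11(13)-trien-12,6-olide | C=C1C(=O)O[C@H]2[C@H]1[C@@H](OC(=O)/C(C)=C/C)C/C(C)=C/C(=O)/C=C(/C)[C@@H]2OO
F4 | step 13 | 3-[(dimethylamino)methylene] derivative of 17 | O=C1C(=CN(C)C)[C@H]2[C@H](O1)/C=C(\C)C[C@H](OCc3ccc(OC)cc3)/C=C(\C)C[C@@H]2O[Si](C)(C)C(C)(C)C
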